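**Retrosynthetic overview**
- Target 23 ⇐ 5-O-benzyl flavanone 22 (hydrogenolysis) ⇐ chroman 19 (O-methylation at C8, desilylation, oxidation at C4). The C5 oxygen is carried as a benzyl ether, not a methyl ether, so that the last step is neutral: C2 is a 2,6-dimethoxybenzylic ether carbon that a Lewis acid could ionise and racemise.
- Ring A (closed last) ⇐ carbene–alkyne–CO benzannulation. The feature used: C5 and C8 of ring A carry oxygen para to each other and flank the C4a–C8a bond shared with ring C. C5 is the carbene carbon of 13 on C4a, C6–C7 come from methoxyacetylene 16, C8 from a CO ligand, and C4a=C8a is the enol ether bond of the dihydropyran.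
- 13 ⇐ vinyl iodide 7 (iodine–lithium exchange, Cr(CO)6, acylation/benzyl alcohol exchange) ⇐ (S)-dihydropyranone 4 (α-iodination, Luche reduction, silylation). Iodine replaces bromine because a brominating agent would attack the 1,3-dimethoxyarene.
- Ring C (closed first) and C2 ⇐ asymmetric hetero-Diels–Alder reaction of 2,6-dimethoxybenzaldehyde 1 with siloxy diene 2; ring B is bought in 1.

Key step: step 8

Assumption: (S)-BINOL is taken as the ligand antipode that sends the diene to the Si face of 1 (giving 2S), by analogy with other BINOL–titanium additions to aldehydes; if the first batch shows the opposite sense, (R)-BINOL is used.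

**Route**

Step 1
Reactants: 1 2,6-dimethoxybenzaldehyde; 2 trans-1-methoxy-3-(trimethylsilyloxy)buta-1,3-diene
Product: 4 (2S)-2-(2,6-dimethoxyphenyl)-2,3-dihydro-4H-pyran-4-one, via Mukaiyama aldol adduct 3 (not isolated)
Conditions: Ti(OiPr)4 (10 mol%), (S)-BINOL (20 mol%), 4 Å MS, Et2O, −20 °C; then TFA (cat.), CH2Cl2, 0 °C, short contact
Reagents that add atoms: none
Why: Catalytic asymmetric hetero-Diels–Alder reaction in its Mukaiyama aldol/cyclisation form: the BINOL–titanium Lewis acid binds the aldehyde, the diene terminus adds to the Si face and sets C2 as S, and brief acid closes the pyranone with loss of methanol and the silyl group.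

Step 2
Reactants: 4 (2S)-2-(2,6-dimethoxyphenyl)-2,3-dihydro-4H-pyran-4-one
Product: 5 (2S)-2-(2,6-dimethoxyphenyl)-5-iodo-2,3-dihydro-4H-pyran-4-one
Conditions: I2 (1.5 equiv), pyridine (3 equiv), CH2Cl2, 0 °C → rt
Reagents that add atoms: iodine, II
Why: α-Iodination of an enone with I2/pyridine, here on a vinylogous ester whose enol ether carbon C5 is the most nucleophilic site; pyridine-buffered I2 is too weak an electrophile for the 1,3-dimethoxyarene, and the mild base leaves C2 alone.

Step 3
Reactants: 5 (2S)-2-(2,6-dimethoxyphenyl)-5-iodo-2,3-dihydro-4H-pyran-4-one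
Product: 6 (2S,4S)-2-(2,6-dimethoxyphenyl)-5-iodo-3,4-dihydro-2H-pyran-4-ol (2,4-cis)
Conditions: NaBH4, CeCl3·7H2O, MeOH, −78 → −40 °C
Reagents that add atoms: none
Why: Luche 1,2-reduction of the α-iodoenone; hydride should attack C4 axially on the half-chair that holds the aryl group pseudo-equatorial, giving the 2,4-cis alcohol by substrate control (this centre is removed in step 11, so its selectivity is not critical).

Step 4
Reactants: 6 (2S,4S)-2-(2,6-dimethoxyphenyl)-5-iodo-3,4-dihydro-2H-pyran-4-ol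
Product: 7 tert-butyl{[(2S,4S)-2-(2,6-dimethoxyphenyl)-5-iodo-3,4-dihydro-2H-pyran-4-yl]oxy}dimethylsilane
Conditions: TBSCl, imidazole, DMF, rt
Reagents that add atoms: tert-butyldimethylsilyl chloride, CC(C)(C)[Si](C)(C)Cl
Why: Standard silylation of a secondary allylic alcohol under basic conditions that spare the acid-sensitive iodo enol ether; the silyl ether masks the hydroxyl for the organolithium step and the benzannulation.

Step 5
Reactants: 7 tert-butyl{[(2S,4S)-2-(2,6-dimethoxyphenyl)-5-iodo-3,4-dihydro-2H-pyran-4-yl]oxy}dimethylsilane; 8 chromium hexacarbonyl Cr(CO)6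
Product: 11 tetramethylammonium pentacarbonyl{[(2S,4S)-4-(tert-butyldimethylsilyloxy)-2-(2,6-dimethoxyphenyl)-3,4-dihydro-2H-pyran-5-yl]carbonyl}chromate, via vinyllithium 9 (not isolated), via lithium acylchromate 10 (not isolated)
Conditions: t-BuLi (2.1 equiv), Et2O, −100 °C, 10 min; Cr(CO)6 (1.1 equiv) in THF, −100 → 0 °C; then Me4NBr, H2O, 0 °C
Reagents that add atoms: tetramethylammonium bromide, C[N+](C)(C)C.[Br-]
Why: Iodine–lithium exchange followed by the Fischer carbene synthesis (organolithium addition to a CO ligand of Cr(CO)6) gives the acylchromate, isolated after cation exchange as the stable ammonium salt; the exchange is run at −100 °C with immediate trapping because lithium on C5 stands anti to the ring oxygen and could open the ring by β-elimination on warming.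

Step 6
Reactants: 11 tetramethylammonium pentacarbonyl{[(2S,4S)-4-(tert-butyldimethylsilyloxy)-2-(2,6-dimethoxyphenyl)-3,4-dihydro-2H-pyran-5-yl]carbonyl}chromate
Product: 13 pentacarbonyl{(benzyloxy)[(2S,4S)-4-(tert-butyldimethylsilyloxy)-2-(2,6-dimethoxyphenyl)-3,4-dihydro-2H-pyran-5-yl]methylidene}chromium, via acetoxycarbene complex 12 (not isolated)
Conditions: AcBr (1.05 equiv), CH2Cl2, −40 °C; then BnOH (1.5 equiv), −40 → 0 °C
Reagents that add atoms: benzyl alcohol, OCc1ccccc1
Why: O-Acylation of the acylchromate gives the acyloxycarbene complex, whose carbene carbon is attacked by benzyl alcohol with loss of acetic acid (the established acyloxy/alkoxy exchange route to alkoxycarbene complexes); this puts on the future C5 oxygen a group that hydrogenolysis removes at the end.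

Step 7
Reactants: 14 chloroacetaldehyde dimethyl acetal
Product: 16 methoxyacetylene, via sodium methoxyacetylide 15 (not isolated)
Conditions: NaNH2 (3 equiv), liq. NH3, −33 °C; NH3 evaporated; then cold satd aq. NaCl, −70 → 40 °C, distilled into a −78 °C trap, taken up in cold THF
Reagents that add atoms: none
Why: Successive amide-induced eliminations of methanol and HCl from the chloro acetal give the ynol ether as its sodium acetylide, which water protonates; the volatile, unstable alkyne is used at once as a cold solution.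

Step 8
Reactants: 13 pentacarbonyl{(benzyloxy)[(2S,4S)-4-(tert-butyldimethylsilyloxy)-2-(2,6-dimethoxyphenyl)-3,4-dihydro-2H-pyran-5-yl]methylidene}chromium; 16 methoxyacetylene
Product: 19 (2S,4S)-5-(benzyloxy)-4-(tert-butyldimethylsilyloxy)-2-(2,6-dimethoxyphenyl)-7-methoxy-3,4-dihydro-2H-chromen-8-ol, via dienylcarbene complex 17 (not isolated), via arene tricarbonylchromium complex 18 (not isolated)
Conditions: 16 (3 equiv, in portions), THF (0.05 M), 50 °C, sealed tube, Ar; then hν (450 nm LED), rt; then air, Et2O, rt, filtration through Celite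
Reagents that add atoms: none
Why: Proposed new method: loss of one CO from 13 at 50 °C lets 16 bind and insert into the Cr=C bond, its CH carbon bonding to the carbene carbon (C5–C6) and its methoxy-bearing carbon becoming the new oxygen-stabilised carbene carbon C7 of 17; CO insertion at C7 gives a dienylketene (C7–C8), whose ketene carbon closes ring A on C8a of the dihydropyran by a 6π-electrocyclisation (six-membered ring, C8–C8a), and enolisation gives the phenol as its Cr(CO)3 complex 18, which air strips of the metal. The closest known reactions are the Dötz benzannulation of cycloalkenyl and dihydropyranyl alkoxycarbene chromium complexes with terminal alkynes, the regioselective insertion of ynamines into the Cr=C bond, and the conversion of isolated alkoxy(dienyl)carbene chromium complexes into ortho-alkoxyphenols by heat or light; an alkoxyacetylene as the alkyne partner of the benzannulation itself is not established. Because the donor-stabilised carbene 17 may be slow to insert CO, the irradiation stage, which drives CO insertion in alkoxycarbene chromium complexes, is part of the procedure. No stereocentre is formed, and C2 and C4 lie away from the metal and keep their configuration. The step needs H at C6 and OMe at C7, and both the polarisation of the ynol ether (nucleophilic CH carbon to the electrophilic carbene carbon) and the usual placing of the larger alkyne substituent next to the CO-derived carbon point this way. It also needs C7 cis to C4a across C5=C6, the geometry that an alkoxy group on the former carbene carbon favours.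

Step 9
Reactants: 19 (2S,4S)-5-(benzyloxy)-4-(tert-butyldimethylsilyloxy)-2-(2,6-dimethoxyphenyl)-7-methoxy-3,4-dihydro-2H-chromen-8-ol
Product: 20 {[(2S,4S)-5-(benzyloxy)-2-(2,6-dimethoxyphenyl)-7,8-dimethoxy-3,4-dihydro-2H-chromen-4-yl]oxy}(tert-butyl)dimethylsilane
Conditions: MeI, K2CO3, DMF, rt, Ar
Reagents that add atoms: iodomethane, CI
Why: Williamson methylation of the C8 phenol, run on freshly isolated 19 to forestall air oxidation of the electron-rich phenol; the silyl and benzyl ethers are inert to carbonate.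

Step 10
Reactants: 20 {[(2S,4S)-5-(benzyloxy)-2-(2,6-dimethoxyphenyl)-7,8-dimethoxy-3,4-dihydro-2H-chromen-4-yl]oxy}(tert-butyl)dimethylsilane
Product: 21 (2S,4S)-5-(benzyloxy)-2-(2,6-dimethoxyphenyl)-7,8-dimethoxy-3,4-dihydro-2H-chromen-4-ol
Conditions: Bu4NF, THF, 0 °C → rt
Reagents that add atoms: none
Why: Fluoride cleavage of the secondary silyl ether under non-acidic conditions, which avoids ionisation at the electron-rich C4 benzylic position.

Step 11
Reactants: 21 (2S,4S)-5-(benzyloxy)-2-(2,6-dimethoxyphenyl)-7,8-dimethoxy-3,4-dihydro-2H-chromen-4-ol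
Product: 22 (2S)-5-(benzyloxy)-2-(2,6-dimethoxyphenyl)-7,8-dimethoxy-2,3-dihydro-4H-chromen-4-one
Conditions: Dess–Martin periodinane, NaHCO3, CH2Cl2, 0 °C → rt
Reagents that add atoms: none
Why: Dess–Martin oxidation of the benzylic alcohol to the chromanone under buffered conditions free of strong acid or base, so that neither a C4 cation nor a C3 enolate (which would open ring C and racemise C2) is formed.

Step 12
Reactants: 22 (2S)-5-(benzyloxy)-2-(2,6-dimethoxyphenyl)-7,8-dimethoxy-2,3-dihydro-4H-chromen-4-one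
Product: 23 (2S)-5-hydroxy-7,8,2',6'-tetramethoxyflavanone
Conditions: H2 (1 atm), 10% Pd/C, EtOAc, rt, stopped after one equivalent of H2
Reagents that add atoms: none
Why: Hydrogenolysis of the primary benzyl ether at C5 under neutral conditions; the hindered secondary C2–O1 bond should be cleaved much more slowly, and with no acid or base present ring C stays closed and C2 stays S.

**Compound list**
1 | 2,6-dimethoxybenzaldehyde | COc1cccc(OC)c1C=O | starting material
2 | trans-1-methoxy-3-(trimethylsilyloxy)buta-1,3-diene | CO/C=C/C(=C)O[Si](C)(C)C | starting material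
3 | (1E,5S)-5-(2,6-dimethoxyphenyl)-1-methoxy-5-(trimethylsilyloxy)pent-1-en-3-one | CO/C=C/C(=O)C[C@H](O[Si](C)(C)C)c1c(OC)cccc1OC | intermediate
4 | (2S)-2-(2,6-dimethoxyphenyl)-2,3-dihydro-4H-pyran-4-one | O=C1C=CO[C@H](c2c(OC)cccc2OC)C1 | intermediate
5 | (2S)-2-(2,6-dimethoxyphenyl)-5-iodo-2,3-dihydro-4H-pyran-4-one | O=C1C(I)=CO[C@H](c2c(OC)cccc2OC)C1 | intermediate
6 | (2S,4S)-2-(2,6-dimethoxyphenyl)-5-iodo-3,4-dihydro-2H-pyran-4-ol (2,4-cis) | IC1=CO[C@H](c2c(OC)cccc2OC)C[C@@H]1O | intermediate
7 | tert-butyl{[(2S,4S)-2-(2,6-dimethoxyphenyl)-5-iodo-3,4-dihydro-2H-pyran-4-yl]oxy}dimethylsilane | IC1=CO[C@H](c2c(OC)cccc2OC)C[C@@H]1O[Si](C)(C)C(C)(C)C | intermediate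
8 | chromium hexacarbonyl, Cr(CO)6 | O=C=[Cr](=C=O)(=C=O)(=C=O)(=C=O)=C=O | starting material
9 | [(2S,4S)-4-(tert-butyldimethylsilyloxy)-2-(2,6-dimethoxyphenyl)-3,4-dihydro-2H-pyran-5-yl]lithium | [Li]C1=CO[C@H](c2c(OC)cccc2OC)C[C@@H]1O[Si](C)(C)C(C)(C)C | intermediate
10 | lithium pentacarbonyl{[(2S,4S)-4-(tert-butyldimethylsilyloxy)-2-(2,6-dimethoxyphenyl)-3,4-dihydro-2H-pyran-5-yl]carbonyl}chromate | [Li+].[O-]C(=[Cr](=C=O)(=C=O)(=C=O)(=C=O)=C=O)C1=CO[C@H](c2c(OC)cccc2OC)C[C@@H]1O[Si](C)(C)C(C)(C)C | intermediate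
11 | tetramethylammonium pentacarbonyl{[(2S,4S)-4-(tert-butyldimethylsilyloxy)-2-(2,6-dimethoxyphenyl)-3,4-dihydro-2H-pyran-5-yl]carbonyl}chromate | C[N+](C)(C)C.[O-]C(=[Cr](=C=O)(=C=O)(=C=O)(=C=O)=C=O)C1=CO[C@H](c2c(OC)cccc2OC)C[C@@H]1O[Si](C)(C)C(C)(C)C | intermediate
12 | pentacarbonyl{(acetyloxy)[(2S,4S)-4-(tert-butyldimethylsilyloxy)-2-(2,6-dimethoxyphenyl)-3,4-dihydro-2H-pyran-5-yl]methylidene}chromium | CC(=O)OC(=[Cr](=C=O)(=C=O)(=C=O)(=C=O)=C=O)C1=CO[C@H](c2c(OC)cccc2OC)C[C@@H]1O[Si](C)(C)C(C)(C)C | intermediate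
13 | pentacarbonyl{(benzyloxy)[(2S,4S)-4-(tert-butyldimethylsilyloxy)-2-(2,6-dimethoxyphenyl)-3,4-dihydro-2H-pyran-5-yl]methylidene}chromium (2,4-cis) | c1ccccc1COC(=[Cr](=C=O)(=C=O)(=C=O)(=C=O)=C=O)C1=CO[C@H](c2c(OC)cccc2OC)C[C@@H]1O[Si](C)(C)C(C)(C)C | intermediate
14 | chloroacetaldehyde dimethyl acetal (2-chloro-1,1-dimethoxyethane) | COC(CCl)OC | starting material
15 | sodium methoxyacetylide | [Na+].[C-]#COC | intermediate
16 | methoxyacetylene | C#COC | intermediate
17 | pentacarbonyl{(2E)-3-(benzyloxy)-3-[(2S,4S)-4-(tert-butyldimethylsilyloxy)-2-(2,6-dimethoxyphenyl)-3,4-dihydro-2H-pyran-5-yl]-1-methoxyprop-2-en-1-ylidene}chromium | COC(=[Cr](=C=O)(=C=O)(=C=O)(=C=O)=C=O)/C=C(/OCc1ccccc1)C1=CO[C@H](c2c(OC)cccc2OC)C[C@@H]1O[Si](C)(C)C(C)(C)C | intermediate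
18 | tricarbonylchromium complex of 19 (Cr(CO)3 η6-bound to ring A, either face; written as two parts) | COc1cc(OCc3ccccc3)c2c(c1O)O[C@H](c1c(OC)cccc1OC)C[C@@H]2O[Si](C)(C)C(C)(C)C.O=C=[Cr](=C=O)=C=O | intermediate
19 | (2S,4S)-5-(benzyloxy)-4-(tert-butyldimethylsilyloxy)-2-(2,6-dimethoxyphenyl)-7-methoxy-3,4-dihydro-2H-chromen-8-ol (2,4-cis) | COc1cc(OCc3ccccc3)c2c(c1O)O[C@H](c1c(OC)cccc1OC)C[C@@H]2O[Si](C)(C)C(C)(C)C | intermediate
20 | {[(2S,4S)-5-(benzyloxy)-2-(2,6-dimethoxyphenyl)-7,8-dimethoxy-3,4-dihydro-2H-chromen-4-yl]oxy}(tert-butyl)dimethylsilane | COc1cc(OCc3ccccc3)c2c(c1OC)O[C@H](c1c(OC)cccc1OC)C[C@@H]2O[Si](C)(C)C(C)(C)C | intermediate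
21 | (2S,4S)-5-(benzyloxy)-2-(2,6-dimethoxyphenyl)-7,8-dimethoxy-3,4-dihydro-2H-chromen-4-ol | COc1cc(OCc3ccccc3)c2c(c1OC)O[C@H](c1c(OC)cccc1OC)C[C@@H]2O | intermediate
22 | (2S)-5-(benzyloxy)-2-(2,6-dimethoxyphenyl)-7,8-dimethoxy-2,3-dihydro-4H-chromen-4-one | COc1cc(OCc3ccccc3)c2c(c1OC)O[C@H](c1c(OC)cccc1OC)CC2=O | intermediate
23 | (2S)-5-hydroxy-7,8,2',6'-tetramethoxyflavanone | COc1cc(O)c2c(c1OC)O[C@H](c1c(OC)cccc1OC)CC2=O | target

**Step count**
Total steps: 12. Longest linear sequence: 11 (steps 1–6 and 8–12; step 7 is the side branch to the alkyne).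

**Steps most likely to fail**

1. Step 8 (proposed new method). The insertion product may stall as a donor-stabilised carbene that does not take up CO, the ynol ether may oligomerise on the metal, or insertion with the wrong alkene geometry may lead to five-membered-ring products. The fallback uses known chemistry, with ring A bought in and ring C closed last; it sets out from 1 and comes back at 23.
 - Claisen–Schmidt condensation of 1 with the known 1-(2-hydroxy-3,4,6-trimethoxyphenyl)ethanone F1 (KOH, EtOH, rt) should give the chalcone (E)-3-(2,6-dimethoxyphenyl)-1-(2-hydroxy-3,4,6-trimethoxyphenyl)prop-2-en-1-one F2.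
 - Oxa-Michael ring closure (NaOAc, EtOH, reflux) should give racemic 5,7,8,2',6'-pentamethoxyflavanone F3.
 - BCl3 (CH2Cl2, −78 → 0 °C) should cleave the C5 methyl ether next to the carbonyl, giving racemic 5-hydroxy-7,8,2',6'-tetramethoxyflavanone F4. The Lewis acid is tolerable here because opening of ring C costs no stereochemistry at the racemic stage.
 - Preparative HPLC on a chiral stationary phase then delivers 23.

2. Step 5. The C5 lithium species may open the ring by anti β-elimination of the ring alkoxide before it adds to Cr(CO)6. The fallback avoids the organolithium; it sets out from 7 and comes back at 11.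
 - Palladium-catalysed hydroxycarbonylation of 7 (Pd(OAc)2, dppf, CO 1 atm, KOAc, wet DMSO, 60 °C) should give (2S,4S)-4-(tert-butyldimethylsilyloxy)-2-(2,6-dimethoxyphenyl)-3,4-dihydro-2H-pyran-5-carboxylic acid F5.
 - 1-Chloro-N,N,2-trimethylprop-1-en-1-amine (CH2Cl2, 0 °C) converts it under neutral conditions into (2S,4S)-4-(tert-butyldimethylsilyloxy)-2-(2,6-dimethoxyphenyl)-3,4-dihydro-2H-pyran-5-carbonyl chloride F6.
 - K2Cr(CO)5, made in the flask from 8 and KC8 (THF, −78 °C), is acylated by F6 to potassium pentacarbonyl{[(2S,4S)-4-(tert-butyldimethylsilyloxy)-2-(2,6-dimethoxyphenyl)-3,4-dihydro-2H-pyran-5-yl]carbonyl}chromate F7.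
 - Exchange with Me4NBr gives 11.

3. Step 1. The di-ortho-substituted, electron-rich aldehyde may give low conversion or poor facial discrimination, and the acid used for ring closure may ionise the benzylic carbon and erode the configuration. The fallback sets C2 by hydrogenation of a ketone; it sets out from 1 and comes back at 4.
 - Roskamp homologation of 1 (ethyl diazoacetate, SnCl2, CH2Cl2) should give ethyl 3-(2,6-dimethoxyphenyl)-3-oxopropanoate F8.
 - Noyori hydrogenation with RuCl2[(R)-BINAP] (H2, EtOH), the antipode that gives (R)-3-hydroxybutanoate from acetoacetate, should give ethyl (3S)-3-(2,6-dimethoxyphenyl)-3-hydroxypropanoate F9.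
 - MeNH(OMe)·HCl and i-PrMgCl (THF, −20 °C) give the Weinreb amide (3S)-3-(2,6-dimethoxyphenyl)-3-hydroxy-N-methoxy-N-methylpropanamide F10.
 - Excess HC≡CMgBr (THF, 0 °C) gives (5S)-5-(2,6-dimethoxyphenyl)-5-hydroxypent-1-yn-3-one F11.
 - Gold-catalysed 6-endo cyclisation of the hydroxyl onto the ynone (Ph3PAuCl/AgOTf cat., CH2Cl2, rt) gives 4.

**Further compounds**
F1 | step 8 | 1-(2-hydroxy-3,4,6-trimethoxyphenyl)ethanone | CC(=O)c1c(O)c(OC)c(OC)cc1OC
F2 | step 8 | (E)-3-(2,6-dimethoxyphenyl)-1-(2-hydroxy-3,4,6-trimethoxyphenyl)prop-2-en-1-one | COc1cccc(OC)c1/C=C/C(=O)c1c(O)c(OC)c(OC)cc1OC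
F3 | step 8 | racemic 5,7,8,2',6'-pentamethoxyflavanone | COc1cc(OC)c2c(c1OC)OC(c1c(OC)cccc1OC)CC2=O
F4 | step 8 | racemic 5-hydroxy-7,8,2',6'-tetramethoxyflavanone | COc1cc(O)c2c(c1OC)OC(c1c(OC)cccc1OC)CC2=O
F5 | step 5 | (2S,4S)-4-(tert-butyldimethylsilyloxy)-2-(2,6-dimethoxyphenyl)-3,4-dihydro-2H-pyran-5-carboxylic acid | OC(=O)C1=CO[C@H](c2c(OC)cccc2OC)C[C@@H]1O[Si](C)(C)C(C)(C)C
F6 | step 5 | (2S,4S)-4-(tert-butyldimethylsilyloxy)-2-(2,6-dimethoxyphenyl)-3,4-dihydro-2H-pyran-5-carbonyl chloride | ClC(=O)C1=CO[C@H](c2c(OC)cccc2OC)C[C@@H]1O[Si](C)(C)C(C)(C)C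
F7 | step 5 | potassium pentacarbonyl{[(2S,4S)-4-(tert-butyldimethylsilyloxy)-2-(2,6-dimethoxyphenyl)-3,4-dihydro-2H-pyran-5-yl]carbonyl}chromate | [K+].[O-]C(=[Cr](=C=O)(=C=O)(=C=O)(=C=O)=C=O)C1=CO[C@H](c2c(OC)cccc2OC)C[C@@H]1O[Si](C)(C)C(C)(C)C
F8 | step 1 | ethyl 3-(2,6-dimethoxyphenyl)-3-oxopropanoate | CCOC(=O)CC(=O)c1c(OC)cccc1OC
F9 | step 1 | ethyl (3S)-3-(2,6-dimethoxyphenyl)-3-hydroxypropanoate | CCOC(=O)C[C@H](O)c1c(OC)cccc1OC
F10 | step 1 | (3S)-3-(2,6-dimethoxyphenyl)-3-hydroxy-N-methoxy-N-methylpropanamide | CON(C)C(=O)C[C@H](O)c1c(OC)cccc1OC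
F11 | step 1 | (5S)-5-(2,6-dimethoxyphenyl)-5-hydroxypent-1-yn-3-one | C#CC(=O)C[C@H](O)c1c(OC)cccc1OC
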